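## Retrosynthetic overview

1. The target is released last by fluoride cleavage of an aryl silyl ether on the phenol.
2. Key disconnection: the enol-ether C(sp2)–O bond, made by copper-mediated oxidative coupling of (S)-encecalol with a cyclic (Z)-alkenyl hemiboronate; the carbinol centre and the alkene geometry are both carried in ready-made.
3. The hemiboronate comes from anti-arylmagnesiation of propargyl alcohol with the Grignard reagent of O-silylated 2-bromo-5-methylphenol, then a boron quench; a five-membered chelate fixes the geometry.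
4. (S)-Encecalol comes from catalytic asymmetric methyl addition to the 6-formylchromene, which comes from Vilsmeier formylation of precocene I.
5. Ring order: the pyran ring of the chromene is made first (3-methoxyphenol + prenal); the oxaborole ring is a temporary ring made in the carbometalation step and opened in the coupling; both benzene rings are bought.

Reading of the target used throughout: ether oxygen and CH2OH are cis on the enol ether (Z), the benzylic carbon is (S), and the aryl group is 2-hydroxy-4-methylphenyl.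

## Route

Step 1
Reactants: 1 3-methoxyphenol, 2 3-methylbut-2-enal
Product: 3 7-methoxy-2,2-dimethyl-2H-chromene (precocene I)
Conditions: PhB(OH)2 (1 equiv, recovered), AcOH, toluene, reflux, Dean–Stark
Reagents that add atoms: none
Why: Phenylboronic acid-templated ortho-C-alkylation of the phenol by the enal gives an ortho-quinone methide that closes by oxa-6π electrocyclisation (chromenylation), and the less hindered ortho position para to OMe reacts, giving the 7-methoxy isomer.

Step 2
Reactants: 3 7-methoxy-2,2-dimethyl-2H-chromene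
Product: 5 7-methoxy-2,2-dimethyl-2H-chromene-6-carbaldehyde, via aryl iminium chloride 4 (not isolated)
Conditions: POCl3, DMF, 0 °C → 50 °C; then H2O, 0 °C
Reagents that add atoms: N,N-dimethylformamide CN(C)C=O; water O
Why: Vilsmeier–Haack formylation, in which the weak chloroiminium electrophile attacks C6 (para to the ring oxygen, ortho to OMe) and spares the acid-sensitive styrenyl double bond, and hydrolysis of iminium 4 gives the aldehyde.

Step 3
Reactants: 5 7-methoxy-2,2-dimethyl-2H-chromene-6-carbaldehyde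
Product: 7 (1S)-1-(7-methoxy-2,2-dimethyl-2H-chromen-6-yl)ethan-1-ol [(S)-encecalol], via methylzinc alkoxide 6 (not isolated)
Conditions: Me2Zn (2 equiv), (−)-MIB [(2S)-3-exo-morpholinoisoborneol, 5 mol%], toluene, 0 °C → rt; then H2O
Reagents that add atoms: dimethylzinc C[Zn]C
Why: Noyori-type amino-alcohol-catalysed dialkylzinc addition, in which the (2S)-ligand–zinc complex delivers CH3 to the Si face of the aryl aldehyde as it does for benzaldehyde, setting the (S) carbinol centre (ee to be checked by chiral HPLC).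

Step 4
Reactants: 8 2-bromo-5-methylphenol
Product: 9 (2-bromo-5-methylphenoxy)tri(propan-2-yl)silane
Conditions: TIPSCl, imidazole, DMF, rt
Reagents that add atoms: chlorotri(propan-2-yl)silane CC(C)[Si](Cl)(C(C)C)C(C)C
Why: Standard phenol silylation; the bulky TIPS ether tolerates Grignard formation and neighbouring alkoxides without silyl migration and is removed by fluoride at the end.

Step 5
Reactants: 9 (2-bromo-5-methylphenoxy)tri(propan-2-yl)silane, 10 prop-2-yn-1-ol
Product: 13 4-{4-methyl-2-[tri(propan-2-yl)silyloxy]phenyl}-1,2-oxaborol-2(5H)-ol, via aryl Grignard reagent 11 (not isolated), via alkenylmagnesium chelate 12 (not isolated)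
Conditions: Mg, THF, 40 °C; then 10 pre-treated with i-PrMgCl (1 equiv, THF, 0 °C), CuI (10 mol%), 0 → 45 °C; then B(OMe)3, −40 °C → rt; then H2O
Reagents that add atoms: trimethyl borate COB(OC)OC; water O
Why: Copper-catalysed anti-carbomagnesiation of the propargylic magnesium alkoxide (Duboudin–Jousseaume reaction) puts the aryl group on C2 and magnesium on C3 cis to CH2O in five-membered chelate 12, which fixes the alkene geometry, and borylation of the alkenyl–Mg bond with retention followed by ring closure gives the cyclic hemiboronate.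

Step 6
Reactants: 7 (1S)-1-(7-methoxy-2,2-dimethyl-2H-chromen-6-yl)ethan-1-ol (1.0 equiv), 13 4-{4-methyl-2-[tri(propan-2-yl)silyloxy]phenyl}-1,2-oxaborol-2(5H)-ol (1.5 equiv)
Product: 15 (2Z)-3-[(1S)-1-(7-methoxy-2,2-dimethyl-2H-chromen-6-yl)ethoxy]-2-{4-methyl-2-[tri(propan-2-yl)silyloxy]phenyl}prop-2-en-1-ol, via mixed boronic ester 14 (not isolated)
Conditions: 4 Å MS, CH2Cl2, rt, 1 h; then Cu(OAc)2 (20 mol%), DMAP (40 mol%), O2 (1 atm), rt; then H2O
Reagents that add atoms: none
Why: Proposed new method: the B–OH of hemiboronate 13 exchanges with secondary alcohol 7 over molecular sieves to give mixed ester 14, so the alkoxide to be coupled sits on the same boron as the alkenyl group; divalent copper binds this oxygen as a Cu–O–B bridge, the alkenyl group moves from boron to copper, and after oxidation to trivalent copper the C(sp2)–O bond is formed by reductive elimination with retention of the ring-defined Z geometry and without touching the carbinol C–O bond, while the ring oxygen stays on boron (primary hydroxyl masked until work-up, and its own coupling would need a four-membered oxete); the closest known reaction type is the Chan–Lam–Evans oxidative O-alkenylation of aliphatic alcohols with alkenyl trifluoroborates or alkenyl pinacol boronates.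

Step 7
Reactants: 15 (2Z)-3-[(1S)-1-(7-methoxy-2,2-dimethyl-2H-chromen-6-yl)ethoxy]-2-{4-methyl-2-[tri(propan-2-yl)silyloxy]phenyl}prop-2-en-1-ol
Product: 16 (2Z)-2-(2-hydroxy-4-methylphenyl)-3-[(1S)-1-(7-methoxy-2,2-dimethyl-2H-chromen-6-yl)ethoxy]prop-2-en-1-ol (target, CNP0279099.1)
Conditions: Bu4NF (1.1 equiv), AcOH (1.1 equiv), THF, 0 °C
Reagents that add atoms: none
Why: Fluoride-mediated desilylation of the aryl silyl ether under acetic-acid-buffered, near-neutral conditions leaves the acid-labile enol ether, the benzylic ether, the chromene and both stereoelements untouched.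

## Compound list

1 | 3-methoxyphenol | COc1cccc(O)c1 | starting material
2 | 3-methylbut-2-enal (prenal) | CC(C)=CC=O | starting material
3 | 7-methoxy-2,2-dimethyl-2H-chromene (precocene I) | COc1ccc2C=CC(C)(C)Oc2c1 | intermediate
4 | N-[(7-methoxy-2,2-dimethyl-2H-chromen-6-yl)methylidene]-N-methylmethanaminium chloride | COc1cc2c(cc1C=[N+](C)C)C=CC(C)(C)O2.[Cl-] | intermediate
5 | 7-methoxy-2,2-dimethyl-2H-chromene-6-carbaldehyde | COc1cc2c(cc1C=O)C=CC(C)(C)O2 | intermediate
6 | methylzinc (1S)-1-(7-methoxy-2,2-dimethyl-2H-chromen-6-yl)ethoxide | COc1cc2c(cc1[C@H](C)O[Zn]C)C=CC(C)(C)O2 | intermediate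
7 | (1S)-1-(7-methoxy-2,2-dimethyl-2H-chromen-6-yl)ethan-1-ol [(S)-encecalol] | COc1cc2c(cc1[C@H](C)O)C=CC(C)(C)O2 | intermediate
8 | 2-bromo-5-methylphenol | Cc1ccc(Br)c(O)c1 | starting material
9 | (2-bromo-5-methylphenoxy)tri(propan-2-yl)silane | Cc1ccc(Br)c(O[Si](C(C)C)(C(C)C)C(C)C)c1 | intermediate
10 | prop-2-yn-1-ol | OCC#C | starting material
11 | {4-methyl-2-[tri(propan-2-yl)silyloxy]phenyl}magnesium bromide | Cc1ccc([Mg]Br)c(O[Si](C(C)C)(C(C)C)C(C)C)c1 | intermediate
12 | 4-{4-methyl-2-[tri(propan-2-yl)silyloxy]phenyl}-2,5-dihydro-1,2-oxamagnesole (Z-alkenylmagnesium alkoxide chelate, Mg cis to CH2O) | Cc1ccc(C2=C[Mg]OC2)c(O[Si](C(C)C)(C(C)C)C(C)C)c1 | intermediate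
13 | 4-{4-methyl-2-[tri(propan-2-yl)silyloxy]phenyl}-1,2-oxaborol-2(5H)-ol | Cc1ccc(C2=CB(O)OC2)c(O[Si](C(C)C)(C(C)C)C(C)C)c1 | intermediate
14 | 2-[(1S)-1-(7-methoxy-2,2-dimethyl-2H-chromen-6-yl)ethoxy]-4-{4-methyl-2-[tri(propan-2-yl)silyloxy]phenyl}-2,5-dihydro-1,2-oxaborole | COc1cc2c(cc1[C@H](C)OB3OCC(c4ccc(C)cc4O[Si](C(C)C)(C(C)C)C(C)C)=C3)C=CC(C)(C)O2 | intermediate
15 | (2Z)-3-[(1S)-1-(7-methoxy-2,2-dimethyl-2H-chromen-6-yl)ethoxy]-2-{4-methyl-2-[tri(propan-2-yl)silyloxy]phenyl}prop-2-en-1-ol | COc1cc2c(cc1[C@H](C)O/C=C(\CO)c1ccc(C)cc1O[Si](C(C)C)(C(C)C)C(C)C)C=CC(C)(C)O2 | intermediate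
16 | (2Z)-2-(2-hydroxy-4-methylphenyl)-3-[(1S)-1-(7-methoxy-2,2-dimethyl-2H-chromen-6-yl)ethoxy]prop-2-en-1-ol | COc1cc2c(cc1[C@H](C)O/C=C(\CO)c1ccc(C)cc1O)C=CC(C)(C)O2 | target

## Step count and risk

Total steps: 7. Longest linear sequence: 5 (steps 1, 2, 3, 6, 7); the aryl branch (steps 4, 5) joins at step 6.

**Most at risk is step 6, the proposed new coupling.** The hindered secondary benzylic alcohol may transfer slowly, and the likely losses are protodeboronation to the 2-arylallyl alcohol, O-alkenylation of the primary hydroxyl once it is set free, and oxidation of 7 to the ketone. The fallback uses known chemistry only; it sets out from chelate 12 (made as in step 5) and from 7, and comes back to the route at 16.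
- Quenching 12 with I2 (THF, −20 °C) instead of B(OMe)3 is the classical iodinolysis of this chelate with retention, and gives (2Z)-3-iodo-2-{4-methyl-2-[tri(propan-2-yl)silyloxy]phenyl}prop-2-en-1-ol F1.
- TBSCl and imidazole in DMF convert it into tert-butyl{[(2Z)-3-iodo-2-{4-methyl-2-[tri(propan-2-yl)silyloxy]phenyl}prop-2-en-1-yl]oxy}dimethylsilane F2.
- Ullmann-type etherification of F2 with 7 (CuI 10 mol%, 3,4,7,8-tetramethyl-1,10-phenanthroline 20 mol%, Cs2CO3, toluene, 80 °C) is the known copper-catalysed coupling of vinyl iodides with alcohols, retentive at the alkene and at the carbinol carbon. It gives tert-butyl{[(2Z)-3-[(1S)-1-(7-methoxy-2,2-dimethyl-2H-chromen-6-yl)ethoxy]-2-{4-methyl-2-[tri(propan-2-yl)silyloxy]phenyl}prop-2-en-1-yl]oxy}dimethylsilane F3.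
- Bu4NF (2.2 equiv) with AcOH in THF removes both silyl groups and gives 16.

**Second is step 5.** The ortho-silyloxy aryl Grignard reagent may add sluggishly to the propargyl alkoxide, and alkyne deprotonation competes. The fallback replaces alkyne carbometalation by carbonyl olefination; it sets out from Grignard reagent 11 and comes back at 13.
- Acylation of 11 with 2-[(tert-butyldimethylsilyl)oxy]-N-methoxy-N-methylacetamide (THF, 0 °C) gives 2-[(tert-butyldimethylsilyl)oxy]-1-{4-methyl-2-[tri(propan-2-yl)silyloxy]phenyl}ethan-1-one F4.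
- Boron–Wittig olefination with CH2(Bpin)2 and lithium 2,2,6,6-tetramethylpiperidide (THF, 0 °C) gives the alkenyl boronate, of which the wanted isomer is tert-butyldimethyl{[(2Z)-2-{4-methyl-2-[tri(propan-2-yl)silyloxy]phenyl}-3-(4,4,5,5-tetramethyl-1,3,2-dioxaborolan-2-yl)prop-2-en-1-yl]oxy}silane F5. The E/Z ratio is not predictable.
- AcOH–THF–H2O at 40 °C cleaves the primary TBS ether but not the aryl TIPS ether. Only the Z isomer can close onto boron, so it alone gives 13 with loss of pinacol, and the open-chain E isomer is separated.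

**Third is step 3.** Methyl transfer from Me2Zn to an electron-rich ortho-methoxy aldehyde is slow, and the ortho-methoxy group may erode the ee. The fallback sets the centre by ketone reduction instead; it sets out from 5 and comes back at 7.
- MeMgBr (THF, −78 °C) gives racemic 1-(7-methoxy-2,2-dimethyl-2H-chromen-6-yl)ethan-1-ol F6.
- MnO2 in CH2Cl2 oxidises it to 1-(7-methoxy-2,2-dimethyl-2H-chromen-6-yl)ethan-1-one (encecalin) F7.
- Noyori asymmetric transfer hydrogenation with RuCl[(S,S)-TsDPEN](p-cymene) and HCO2H/Et3N gives 7, the (S,S) catalyst giving (S)-1-arylethanols.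

Handling note: 7, 15 and 16 ionise easily at the benzylic carbon, so work-ups stay neutral to slightly basic and chromatography uses Et3N-deactivated silica.

## Further compounds

F1 | step 6 | (2Z)-3-iodo-2-{4-methyl-2-[tri(propan-2-yl)silyloxy]phenyl}prop-2-en-1-ol | I/C=C(\CO)c1ccc(C)cc1O[Si](C(C)C)(C(C)C)C(C)C
F2 | step 6 | tert-butyl{[(2Z)-3-iodo-2-{4-methyl-2-[tri(propan-2-yl)silyloxy]phenyl}prop-2-en-1-yl]oxy}dimethylsilane | I/C=C(\CO[Si](C)(C)C(C)(C)C)c1ccc(C)cc1O[Si](C(C)C)(C(C)C)C(C)C
F3 | step 6 | tert-butyl{[(2Z)-3-[(1S)-1-(7-methoxy-2,2-dimethyl-2H-chromen-6-yl)ethoxy]-2-{4-methyl-2-[tri(propan-2-yl)silyloxy]phenyl}prop-2-en-1-yl]oxy}dimethylsilane | COc1cc2c(cc1[C@H](C)O/C=C(\CO[Si](C)(C)C(C)(C)C)c1ccc(C)cc1O[Si](C(C)C)(C(C)C)C(C)C)C=CC(C)(C)O2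
F4 | step 5 | 2-[(tert-butyldimethylsilyl)oxy]-1-{4-methyl-2-[tri(propan-2-yl)silyloxy]phenyl}ethan-1-one | Cc1ccc(C(=O)CO[Si](C)(C)C(C)(C)C)c(O[Si](C(C)C)(C(C)C)C(C)C)c1
F5 | step 5 | tert-butyldimethyl{[(2Z)-2-{4-methyl-2-[tri(propan-2-yl)silyloxy]phenyl}-3-(4,4,5,5-tetramethyl-1,3,2-dioxaborolan-2-yl)prop-2-en-1-yl]oxy}silane | CC1(C)OB(/C=C(\CO[Si](C)(C)C(C)(C)C)c2ccc(C)cc2O[Si](C(C)C)(C(C)C)C(C)C)OC1(C)C
F6 | step 3 | rac-1-(7-methoxy-2,2-dimethyl-2H-chromen-6-yl)ethan-1-ol | COc1cc2c(cc1C(C)O)C=CC(C)(C)O2
F7 | step 3 | 1-(7-methoxy-2,2-dimethyl-2H-chromen-6-yl)ethan-1-one (encecalin) | COc1cc2c(cc1C(C)=O)C=CC(C)(C)O2
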